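**Two runs.** The violet run held 0.15 M of starting material and the ochre run 0.22 M, yet at 20.0 min the target stood at 22.2% and 22.4% of the charge, a gap smaller than the scatter of 0.5 percentage points.

| setting | violet | ochre | flask |
|---|---|---|---|
| starting material | 0.15 M | 0.22 M | 0.30 M |
| protic impurity | 0.090 M | 0.090 M | 0.0900 M |
| remark | run made earlier | run made earlier |  |
| time |  |  | 1.0 h |

| violet: time / min | violet: target / % | ochre: time / min | ochre: target / % |
|---|---|---|---|
| 4.00 | 8.0 | 4.00 | 7.1 |
| 8.00 | 15.4 | 8.00 | 15.9 |
| 20.0 | 22.2 | 20.0 | 22.4 |
| 40.0 | 11.9 | 40.0 | 13.1 |

(standard deviation of a reading: 0.5 percentage points)

1. the moment within 1.0 h at which there is most target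
2. the amount of target, in percent of the starting material charged, at that time
3. earliest time at which at least nineteen twentieths of that best amount are there
4. latest time at which they still are



**Bench rule.** When percentage curves overlap like this, the bench habit is to call the change first order, meaning that rate goes with amount, and to copy the curve to the next charge. I did that for the flask: a peak near 20.0 min, a little above the 22.2% read in the violet run.

**Fall constant.** Past the peak, I wanted the time constant of the fall, the time in which the target shrinks by a factor of e, net of whatever is still being made. The drop from 20.0 min to 40.0 min, taken over both runs, reads 34.5 min.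

**The border.** The copy assumes that other amounts keep their proportion to the charge or play no part, but c(protic impurity) stayed put while c(starting material) rose. Impurity per starting material went from 0.600 in the violet run to 0.409 in the ochre run, and it is 0.300 in the flask, lower than in either run. So my copy stands beyond what the runs tested. At 40.0 min the ochre reading already lay above the violet one, by 1.2 points.

**The forecast.** The forecast, higher and earlier than my figure, gave 25.5% at 0.25 h, with the band from 0.21 h to 0.29 h, expecting the flask to “follow the same percentage curve”.

**The result.** The flask peaked at 0.296 h with 23.8%, and the band ran from 0.223 h to 0.386 h.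

    target → over-reaction product (k = 0.0523 min⁻¹)
    starting material ⇌ intermediate (K = 0.890, k = 0.125 min⁻¹)
    starting material → side product (k = 0.0263 min⁻¹)
    intermediate → target (k = 0.149 min⁻¹)
    starting material + protic impurity → quenched substrate (k = 0.707 M⁻¹ min⁻¹)

**The tail.** At 1.00 h, the flask made target more slowly than it used it up, at 0.136 of that rate, each step taken net. Carrying the peak forward from 0.296 h with the time constant of 34.5 min gives 6.99% at 1.00 h, and the flask held 5.97%.

Readings and results were computed from invented constants; noise was put on by code.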